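In the closed, stirred vessel the solid substrate passes into solution as starting material, which may go on to target and to isomer of the product A, so the quantity to follow is the share of that isomer in itself plus target.

| flask | solid substrate | remark | time |
|---|---|---|---|
| south-east | 0.046 M | run made earlier |  |
| north-west | 0.10 M | run made earlier |  |
| flask | 0.069 M |  | 6.0 d |

| run | time / d | isomer of the product A / % | target / % |
|---|---|---|---|
| south-east | 0.417 | 0 | 13.9 |
| south-east | 1.04 | 0.6 | 34.2 |
| south-east | 2.08 | 1.0 | 44.0 |
| south-east | 3.00 | 1.7 | 45.3 |
| south-east | 4.00 | 2.1 | 45.0 |
| south-east | 6.00 | 3.5 | 44.7 |
| south-east | 8.00 | 3.5 | 44.5 |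
| north-west | 1.04 | 0.3 | 15.3 |
| north-west | 2.08 | 1.3 | 22.8 |
| north-west | 3.00 | 1.2 | 26.6 |
| north-west | 4.00 | 1.8 | 27.7 |
| north-west | 5.00 | 1.4 | 29.1 |
| north-west | 6.00 | 2.6 | 28.5 |
| north-west | 8.00 | 2.3 | 29.3 |

(scatter of a reading: 0.5 percentage points)

- given per volume of solution although it is solid: solid substrate
- what may be going on: starting material <-> target; starting material <-> isomer of the product A; target <-> isomer of the product B; solid substrate <-> starting material
- at the start none of the solid substrate is in solution

1. share of isomer of the product A in isomer of the product A plus target at 2.5 h
2. share of isomer of the product A in isomer of the product A plus target at 20 h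
3. share of isomer of the product A in isomer of the product A plus target at 6.0 d

The first way to the share at 6.0 d reads it straight from the runs at that time: 7.26% in the south-east run and 8.36% in the north-west run. The second way sets those readings aside and uses the ends of each run. The share rises from 1.72% at 1.04 d to 7.29% at 8.00 d in the south-east run, and from 1.92% to 7.28% over the same times in the north-west run. That makes 0.00800 /d in the first and 0.00769 /d in the second, although the north-west run holds twice the charge. Their mean, 0.00785 /d, is the climb: the gain in the share per day, the pace of a drift from kinetic towards thermodynamic control.

Laid as a straight line from the mean early share 1.82%, the climb gives 5.72% at 6.0 d, so the two ways part. The first way is the one that cheats: the north-west share reads 4.59% at 5.00 d and 8.36% a day later, a jump of 0.0377 /d, larger than the climb, and each reading scatters by 0.5 percentage points.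

The reckoning here therefore commits to the line: 1.09% at 2.5 h, 1.66% at 20 h and 5.72% at 6.0 d. The forecast stands higher, with 1.8%, 2.2% and 7.3%, and its ground for expecting the share to barely depend on the loading is that “both isomers form from the same dissolved starting material”.

The flask gives 1.14%, 1.71% and 5.99%, and the forecast holds within its margins.

starting material ⇌ target (K = 1.10, k = 0.0470 /h); starting material ⇌ isomer of the product A (K = 59.0, k = 5.00 × 10⁻⁴ /h); target ⇌ isomer of the product B (K = 0.250, k = 0.0600 /h); solid substrate ⇌ starting material, rate k4*(cs4 - [starting material]) while solid is left; crystals form when [starting material] > cs4 (solubility = 27.0 mM, k = 0.410 /h) Isomer of the product B stands at 10.6% of the charge in this flask at 6.00 d, yet the passing of target into it makes no difference to the share. The climb, laid on this flask's share at 20 h, carries it to 5.77% at 6.0 d. The neighbour flask with 0.12 M of solid substrate keeps 45.6% of its charge as solid at 6.00 d, more than the 5.35% here, and the climb laid on its 1.71% gives 5.77%, where that neighbour stands at 5.99%.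

(The numbers in the tables were generated by integration from invented constants; the scatter is artificial.)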